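**Retrosynthetic overview**

- Feature: C4 of the tetralone is the benzylic carbon on C1′ of the naphthalene, para to the free C4′–OH. It is bonded to C4a, which is para to the C7–OH of the catechol ring. The C4–C4a bond therefore joins a naphthoquinone-methide carbon to a phenol para-carbon.
- Disconnection 1 (last bond, only ring formed): C4–C4a, closing the cyclohexanone ring by a catalytic asymmetric Friedel–Crafts alkylation of the racemic carbinol 13.
- Disconnection 2: C1–C8a, the aryl ketone from a 2,3-bis(silyloxy)phenyllithium and the γ-naphthyl-γ-butyrolactone 7.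
- Disconnection 3: C4–C1′, from the 1-lithionaphthalene (para-bromination of 5-methoxy-1-naphthol) and methyl 4-oxobutanoate. Both arenes are bought; the lactone ring is only a temporary carrier of the chain.

Key step: step 7

Assumption: the sense of induction of a given phosphoric acid enantiomer cannot be predicted with certainty, so the TRIP enantiomer that gives 15 is to be chosen from the outcome of a first run, both being equally available. Compounds 12 and 13 are drawn as open hydroxy ketones, although they may sit in equilibrium with their cyclic lactols, which converge on the same methide. The target centre C4 is S (CIP order C4a > C1′ > C3 > H).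

**Route**

Step 1
Reactants: 1 5-methoxy-1-naphthol
Product: 2 4-bromo-5-methoxynaphthalen-1-ol
Conditions: NBS (1.0 equiv), MeCN, −20 → 0 °C, dark
Reagents that add atoms: N-bromosuccinimide, O=C1CCC(=O)N1Br
Why: Electrophilic aromatic bromination, in which the free hydroxyl is the strongest donor and NBS in polar acetonitrile should attack the α-position para to it (C4), the site at which 1,5-dialkoxynaphthalenes are also substituted, while one equivalent at low temperature limits ortho- and over-bromination.

Step 2
Reactants: 2 4-bromo-5-methoxynaphthalen-1-ol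
Product: 3 [(4-bromo-5-methoxynaphthalen-1-yl)oxy]triisopropylsilane
Conditions: TIPSCl, imidazole, DMF, rt
Reagents that add atoms: chlorotriisopropylsilane, CC(C)[Si](Cl)(C(C)C)C(C)C
Why: Standard silylation of a phenol, with the triisopropylsilyl ether chosen because it should resist the organolithium and the lithium methoxide of step 3 and still fall to fluoride.

Step 3
Reactants: 3 [(4-bromo-5-methoxynaphthalen-1-yl)oxy]triisopropylsilane; 4 methyl 4-oxobutanoate
Product: 7 rac-5-[8-methoxy-4-(triisopropylsilyloxy)naphthalen-1-yl]oxolan-2-one, via naphthyllithium 5 (not isolated), via lithium alkoxide ester 6 (not isolated)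
Conditions: n-BuLi (1.05 equiv), THF, −78 °C; then 4 (1.2 equiv), −78 °C → rt; aq NH4Cl
Reagents that add atoms: none
Why: Bromine–lithium exchange followed by 1,2-addition of the aryllithium to the aldehyde, which is far more electrophilic than the ester at −78 °C, and lactonisation of the γ-alkoxide onto the methyl ester on warming; the new carbinol centre is racemic, which is acceptable because it is erased in step 7.

Step 4
Reactants: 8 3-bromocatechol
Product: 9 1-bromo-2,3-bis(tert-butyldimethylsilyloxy)benzene
Conditions: TBSCl (2.5 equiv), imidazole, DMF, rt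
Reagents that add atoms: tert-butyldimethylsilyl chloride, CC(C)(C)[Si](C)(C)Cl
Why: Standard bis-silylation of a catechol, giving ethers that tolerate the halogen–metal exchange at low temperature and are removed under near-neutral fluoride conditions.

Step 5
Reactants: 9 1-bromo-2,3-bis(tert-butyldimethylsilyloxy)benzene; 7 rac-5-[8-methoxy-4-(triisopropylsilyloxy)naphthalen-1-yl]oxolan-2-one
Product: 12 rac-1-[2,3-bis(tert-butyldimethylsilyloxy)phenyl]-4-hydroxy-4-[8-methoxy-4-(triisopropylsilyloxy)naphthalen-1-yl]butan-1-one, via aryllithium 10 (not isolated), via lithium lactolate 11 (not isolated)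
Conditions: 9 (1.1 equiv), t-BuLi (2.2 equiv), Et2O, −78 °C; then 7 in THF, −78 °C; aq NH4Cl at −78 °C
Reagents that add atoms: none
Why: Bromine–lithium exchange and nucleophilic acyl addition of the aryllithium to the γ-lactone, which should stop at the ketone oxidation level because the tetrahedral lithium lactolate is stable at −78 °C and opens to the hydroxy ketone only on protic quench; ether solvent and strict cold handling keep the ortho-silyloxy aryllithium from O→C silyl migration.

Step 6
Reactants: 12 rac-1-[2,3-bis(tert-butyldimethylsilyloxy)phenyl]-4-hydroxy-4-[8-methoxy-4-(triisopropylsilyloxy)naphthalen-1-yl]butan-1-one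
Product: 13 rac-1-(2,3-dihydroxyphenyl)-4-hydroxy-4-(4-hydroxy-8-methoxynaphthalen-1-yl)butan-1-one
Conditions: TBAF (3.5 equiv), AcOH (3.5 equiv), THF, 0 °C, Ar; pH 7 buffer work-up, used promptly
Reagents that add atoms: none
Why: Fluoride cleavage of the three aryl silyl ethers, with acetic acid buffering to keep the medium near neutral so that the catechol is not oxidised as its anion and the p-hydroxynaphthyl carbinol is neither ionised by acid nor eliminated by base.

Step 7
Reactants: 13 rac-1-(2,3-dihydroxyphenyl)-4-hydroxy-4-(4-hydroxy-8-methoxynaphthalen-1-yl)butan-1-one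
Product: 15 (4S)-7,8-dihydroxy-4-(4-hydroxy-8-methoxynaphthalen-1-yl)-3,4-dihydronaphthalen-1(2H)-one, via naphthoquinone methide 14 (not isolated)
Conditions: TRIP (10 mol %, used as whichever enantiomer delivers (S)-15), CH2Cl2 (0.01 M), 4 Å MS, 0 °C → rt, Ar
Reagents that add atoms: none
Why: The chiral phosphoric acid protonates the carbinol (or lactol) oxygen and water leaves with push from the para naphthol oxygen, so both enantiomers of 13 converge on the planar naphthoquinone methide 14, held to the phosphate by hydrogen bonding at the methide oxygen, which makes the step stereoconvergent. The closest known reaction type is the chiral phosphoric acid-catalysed enantioselective 1,6-addition (Friedel–Crafts) of phenols and other electron-rich arenes to para-quinone methides generated in situ from para-hydroxybenzyl alcohols, here run intramolecularly. The cyclohexanone ring closes 6-exo-trig by attack of the aryl carbon para to the 3-hydroxyl (future C4a) on the exocyclic methide carbon (future C4), followed by rearomatisation of both rings. The C4 stereocentre is set by enantiofacial discrimination of the methide within the catalyst pocket, the 3,3′-aryl groups shielding one face; the peri-methoxy group should enforce a single methide geometry (chain syn to C2′–H), and because the nucleophile's para-hydroxyl lies about 9 Å from the methide oxygen, a two-point bridge by one phosphate is not relied on. The step needs C- over O-alkylation and a single ring size: only the carbon ortho to the acyl group and para to the 3-hydroxyl can reach the methide in a six-membered transition state, and O-attack by the 2-hydroxyl or the ketone gives ethers that re-ionise under the acid, so the C–C bond is the sink. High dilution is used to suppress intermolecular attack by the naphthol.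

**Compound list**

1 | 5-methoxy-1-naphthol | COc1cccc2c(O)cccc12 | starting material
2 | 4-bromo-5-methoxynaphthalen-1-ol | COc1cccc2c(O)ccc(Br)c12 | intermediate
3 | [(4-bromo-5-methoxynaphthalen-1-yl)oxy]triisopropylsilane | COc1cccc2c(O[Si](C(C)C)(C(C)C)C(C)C)ccc(Br)c12 | intermediate
4 | methyl 4-oxobutanoate | COC(=O)CCC=O | starting material
5 | [8-methoxy-4-(triisopropylsilyloxy)naphthalen-1-yl]lithium | COc1cccc2c(O[Si](C(C)C)(C(C)C)C(C)C)ccc([Li])c12 | intermediate
6 | lithium alkoxide of racemic methyl 4-hydroxy-4-[8-methoxy-4-(triisopropylsilyloxy)naphthalen-1-yl]butanoate | COC(=O)CCC(O[Li])c1ccc(O[Si](C(C)C)(C(C)C)C(C)C)c2cccc(OC)c12 | intermediate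
7 | rac-5-[8-methoxy-4-(triisopropylsilyloxy)naphthalen-1-yl]oxolan-2-one | O=C1CCC(O1)c1ccc(O[Si](C(C)C)(C(C)C)C(C)C)c2cccc(OC)c12 | intermediate
8 | 3-bromocatechol | Oc1cccc(Br)c1O | starting material
9 | 1-bromo-2,3-bis(tert-butyldimethylsilyloxy)benzene | CC(C)(C)[Si](C)(C)Oc1cccc(Br)c1O[Si](C)(C)C(C)(C)C | intermediate
10 | [2,3-bis(tert-butyldimethylsilyloxy)phenyl]lithium | CC(C)(C)[Si](C)(C)Oc1cccc([Li])c1O[Si](C)(C)C(C)(C)C | intermediate
11 | lithium 2-[2,3-bis(tert-butyldimethylsilyloxy)phenyl]-5-[8-methoxy-4-(triisopropylsilyloxy)naphthalen-1-yl]oxolan-2-olate (diastereomer mixture, racemic) | [Li]OC1(CCC(O1)c1ccc(O[Si](C(C)C)(C(C)C)C(C)C)c2cccc(OC)c12)c1cccc(O[Si](C)(C)C(C)(C)C)c1O[Si](C)(C)C(C)(C)C | intermediate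
12 | rac-1-[2,3-bis(tert-butyldimethylsilyloxy)phenyl]-4-hydroxy-4-[8-methoxy-4-(triisopropylsilyloxy)naphthalen-1-yl]butan-1-one | COc1cccc2c(O[Si](C(C)C)(C(C)C)C(C)C)ccc(C(O)CCC(=O)c3cccc(O[Si](C)(C)C(C)(C)C)c3O[Si](C)(C)C(C)(C)C)c12 | intermediate
13 | rac-1-(2,3-dihydroxyphenyl)-4-hydroxy-4-(4-hydroxy-8-methoxynaphthalen-1-yl)butan-1-one | COc1cccc2c(O)ccc(C(O)CCC(=O)c3cccc(O)c3O)c12 | intermediate
14 | 4-[4-(2,3-dihydroxyphenyl)-4-oxobutylidene]-5-methoxynaphthalen-1(4H)-one (chain syn to C3–H) | O=C1C=C/C(=C\CCC(=O)c2cccc(O)c2O)c2c(OC)cccc12 | intermediate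
15 | (4S)-7,8-dihydroxy-4-(4-hydroxy-8-methoxynaphthalen-1-yl)-3,4-dihydronaphthalen-1(2H)-one | COc1cccc2c(O)ccc([C@@H]3CCC(=O)c4c3ccc(O)c4O)c12 | target

**Count**

Total steps: 7. Longest linear sequence: 6 steps (1 → 2 → 3 → 7 → 12 → 13 → 15; step 4 is a one-step side branch).

**Steps most likely to fail**

1. Step 7. Facial discrimination of the methide may be poor, because the catalyst is anchored only at the methide oxygen. Attack by the acyl-deactivated ring may also be slow enough for intermolecular alkylation of the naphthol or drift to the vinylnaphthol tautomer to compete. Fallback (stereocontrol by resolution instead of catalysis): starting from 13, ring closure with an achiral Brønsted acid (diphenyl phosphate or TsOH in CH2Cl2/HFIP at high dilution) should give racemic 7,8-dihydroxy-4-(4-hydroxy-8-methoxynaphthalen-1-yl)-3,4-dihydronaphthalen-1(2H)-one F1. Preparative chromatography on a chiral stationary phase then separates the enantiomers and returns to the route at 15.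

2. Step 5. The ortho-silyloxy aryllithium may undergo O→C silyl migration on any warming. The lactolate may collapse and take up a second aryllithium, or the lactone may be enolised instead of attacked. Fallback (Weinreb amide as acyl donor, arylmagnesium as nucleophile): starting from 7, aminolysis with MeNHOMe·HCl/AlMe3 should give racemic 4-hydroxy-N-methoxy-N-methyl-4-[8-methoxy-4-(triisopropylsilyloxy)naphthalen-1-yl]butanamide F2, which is silylated at once (TESCl, imidazole) to its triethylsilyl ether F3. Bromide 9 is converted with magnesium into [2,3-bis(tert-butyldimethylsilyloxy)phenyl]magnesium bromide F4, which does not suffer the silyl shift and adds once to F3. This should give racemic 1-[2,3-bis(tert-butyldimethylsilyloxy)phenyl]-4-(triethylsilyloxy)-4-[8-methoxy-4-(triisopropylsilyloxy)naphthalen-1-yl]butan-1-one F5. Buffered TBAF at rt removes all four silyl groups and returns to the route at 13.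

3. Step 3. The basic naphthyllithium may take a proton from the α-methylene of the aldehyde instead of adding, and the liberated methoxide may start to cleave the aryl silyl ether before quench. Fallback (non-basic three-carbon nucleophile on a naphthaldehyde): starting from 3, the aryllithium 5 is formylated with DMF to 8-methoxy-4-(triisopropylsilyloxy)-1-naphthaldehyde F6. Ethyl 3-bromopropanoate and zinc dust (cat. I2, DMA) give bromo(3-ethoxy-3-oxopropyl)zinc F7, which after transmetalation with ClTi(OiPr)3 should add to F6 to give racemic ethyl 4-hydroxy-4-[8-methoxy-4-(triisopropylsilyloxy)naphthalen-1-yl]butanoate F8. F8 lactonises on warming in toluene and returns to the route at 7.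

**Further compounds**

F1 | step 7 | rac-7,8-dihydroxy-4-(4-hydroxy-8-methoxynaphthalen-1-yl)-3,4-dihydronaphthalen-1(2H)-one | COc1cccc2c(O)ccc(C3CCC(=O)c4c3ccc(O)c4O)c12
F2 | step 5 | rac-4-hydroxy-N-methoxy-N-methyl-4-[8-methoxy-4-(triisopropylsilyloxy)naphthalen-1-yl]butanamide | CON(C)C(=O)CCC(O)c1ccc(O[Si](C(C)C)(C(C)C)C(C)C)c2cccc(OC)c12
F3 | step 5 | rac-N-methoxy-N-methyl-4-(triethylsilyloxy)-4-[8-methoxy-4-(triisopropylsilyloxy)naphthalen-1-yl]butanamide | CON(C)C(=O)CCC(O[Si](CC)(CC)CC)c1ccc(O[Si](C(C)C)(C(C)C)C(C)C)c2cccc(OC)c12
F4 | step 5 | [2,3-bis(tert-butyldimethylsilyloxy)phenyl]magnesium bromide | CC(C)(C)[Si](C)(C)Oc1cccc([Mg]Br)c1O[Si](C)(C)C(C)(C)C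
F5 | step 5 | rac-1-[2,3-bis(tert-butyldimethylsilyloxy)phenyl]-4-(triethylsilyloxy)-4-[8-methoxy-4-(triisopropylsilyloxy)naphthalen-1-yl]butan-1-one | COc1cccc2c(O[Si](C(C)C)(C(C)C)C(C)C)ccc(C(O[Si](CC)(CC)CC)CCC(=O)c3cccc(O[Si](C)(C)C(C)(C)C)c3O[Si](C)(C)C(C)(C)C)c12
F6 | step 3 | 8-methoxy-4-(triisopropylsilyloxy)-1-naphthaldehyde | COc1cccc2c(O[Si](C(C)C)(C(C)C)C(C)C)ccc(C=O)c12
F7 | step 3 | bromo(3-ethoxy-3-oxopropyl)zinc | CCOC(=O)CC[Zn]Br
F8 | step 3 | rac-ethyl 4-hydroxy-4-[8-methoxy-4-(triisopropylsilyloxy)naphthalen-1-yl]butanoate | CCOC(=O)CCC(O)c1ccc(O[Si](C(C)C)(C(C)C)C(C)C)c2cccc(OC)c12
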